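## The problem

Compound 26 is a (2S)-flavanone. A phloroglucinol ring A is fused to the dihydropyranone ring C, and C2 of ring C carries a resorcinol ring B; three prenyl groups sit at C6, C8 and C3', and four phenols at C5, C7, C2' and C4'. C2 is the only stereocentre, so nothing in the substrate can direct it and it has to come from a reagent. It is also fragile: base opens ring C by retro-oxa-Michael loss of the O1 phenoxide, and acid can ionise the benzylic C2–O1 bond with help from the 2'- and 4'-oxygens. The prenyl groups exclude hydrogenolysis, strong Lewis acids and electrophilic oxidants, and each lies ortho to a phenol onto which strong acid would close it as a chroman. Ring A is the easy half, because the two free ring carbons of a phloroacetophenone are equivalent and both are to be prenylated. Ring B is the hard half: it is 1,2,3,4-tetrasubstituted, with the C3' prenyl wedged between O2' and O4', and direct prenylation of a 2,4-dioxygenated aryl group does not choose C3' over C5' reliably. What makes a construction of ring B possible is that its atoms divide into C1'–C6'–C5' plus C2'=O, the pattern of a vinylketene, and C3'(prenyl)–C4'–O, the pattern of a silyl ynol ether, so the ring can be assembled from open-chain pieces with both oxygens and the prenyl group already in place.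

## Retrosynthesis

**26 from 24 (through 25).** Only O–C and O–Si bonds of protecting groups are cut. Acetals on O5, O7 and O2' and a silyl group on O4' are chosen because benzyl or methyl ethers cannot be removed beside three prenyl groups. The forward step must free four phenols without epimerising C2 or cyclising a prenyl group, so fluoride is buffered and the acid is dilute.

**24 from 23.** The C2–H and C3–H bonds are cut, which leads back to the flavone. The flavone is flat, achiral and stable to light, heat and base, so the fragile stereocentre appears only one step before the end. Closing ring C from a chalcone by oxa-Michael addition would set C2 with much less control. The forward step asks a chiral copper hydride to choose one face of C2 and to ignore three isolated trisubstituted alkenes.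

**23 from 22.** The O2'–C acetal bond is cut. The free phenol of 22 would quench the hydride reagent, and an acetal leaves with the ring A acetals at the end.

**22 from 13 and 17.** Four ring B bonds are cut: C5'–C6', C2'–C3', C4'–C5' and C1'–C2'. Cutting C2–C1' instead (aryl coupling or an acylation route) would leave the 1,2,3,4-pattern of ring B unsolved, and cutting the C3'–prenyl bond would demand a regioselective prenylation that resorcinols do not give. The precursors are far simpler: a chromone carrying a four-carbon diazo enone chain (13) and a seven-carbon silyl ynol ether (17). The forward reaction must add the ynol ether to the ketene in one orientation and must run in the presence of a chromone chromophore.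

**13 from 11.** The C=N2 bond is cut back to the methyl ketone. Diazo transfer is preferred to acylating a diazoalkane with the unsaturated acid chloride, because a diazoalkane would add across the electron-poor double bond.

**11 from 8 and 9.** The side-chain C=C bond is cut back to aldehyde 10 and the acetonyl ylide 9. Since 10 is expected to hydrate readily, it is generated from carbinol 8 and trapped in the same flask.

**8 from 7, and 7 from 6.** These are an ester reduction and the protection of O5 and O7; no skeletal bond changes.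

**6 from 3 and 4.** The C3–C2 and O1–C2 bonds of the pyranone are cut (through diketo ester 5). The two ortho hydroxyls of 3 are equivalent, so only one chromone can form, and oxalate 4 delivers C2 with a carboxylate handle for the side chain.

**3 from 1 and 2.** Two aryl–allyl bonds are cut. Both free ring positions of 1 are equivalent and both are needed, so direct C-prenylation has no regiochemical question, only one of yield.

**17 from 14.** The alkyne C–C bond to the prenyl-bearing carbon is cut. One-carbon homologation of ester 14 to the ynolate 16 (through 15) and O-silylation give the ynol ether in one flask.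

## Roads not taken

**Alternative 1:** The cut is at the three aryl–allyl bonds C6–C, C8–C and C3'–C, traced back to the O–allyl bonds of 5,7,2'-tris(allyloxy)-4'-(methoxymethoxy)flavone A2. Heating A2 to about 200 °C would move the three allyl groups by [3,3] shifts to give 6,8,3'-triallyl-5,7,2'-trihydroxy-4'-(methoxymethoxy)flavone A1; threefold cross-metathesis with the second-generation Grubbs catalyst would then turn allyl into prenyl.
- Merits: A2 comes from classical flavone chemistry, no diazo compound or lamp is needed, and in ring B the O2' allyl group has only C3' to go to, so the hard regiochemical question is answered cleanly.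
- Weak points: in ring A the O7 allyl group can reach C6 or C8, while the O5 group can reach only C6, so every O7-to-C6 event leaves the O5 group without an ortho site and mixtures must be expected. The chelated O5 has to be allylated first, the freed ortho-allylphenols can close to dihydrobenzofurans at that temperature, three metatheses must all go to completion, and the phenols need protection again before the reduction.
- Comparison: this road is shorter to the flavone and equal in ring B regiocontrol. The chosen plan sets against it that ring A is prenylated on a symmetric acetophenone where no choice arises, that prenyl groups enter as such, and that nothing is heated above 80 °C.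

**Alternative 2:** The cut is at C3–C4 and O1–C2 of ring C. A chiral phosphoric acid would turn salicylaldehyde A5 and an orthoformate into a 4-methoxy ortho-quinone methide, which adds styrene A4 in a [4+2] reaction to give the (2S)-cis-4-methoxyflavan A3.
- Merits: the route is convergent, and ring C and the C2 stereocentre are made in one catalytic step. In this it is better than the chosen plan, which needs a separate asymmetric reduction.
- Weak points: A3 is at the wrong oxidation level at C4, and turning a benzylic methyl ether into a ketone beside three prenyl groups and two electron-rich rings is not a gentle operation. The 2-aryl benzylic ether of A3, with oxygen at C2' and C4', can ionise under the acidic catalyst that forms it. Above all, A4 already contains the 1,2,3,4-pattern of ring B, so the main problem is moved to the synthesis of A4 and not solved.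
- Comparison: the chosen plan sets against the stereochemical economy of this road a ring B whose substitution is fixed by construction and a C4 carbonyl that is present from the start.

**Alternative 3:** The cut is at C8–C8a, C5–C6, C7–C8 and C4a–C5, so that ring A is built on a pyranone. Photolysis of diazo ketone A7 with the ynol ether 17 would give 5-hydroxy-6,8-diprenyl-7-(triisopropylsilyloxy)chromone A6.
- Merits: it uses the same alkyne 17, and A6 is unsubstituted at C2, so ring B might be added with stereocontrol by asymmetric conjugate arylation with boronic acid A8. That would make the C2–C1' bond and the stereocentre together and shorten the end game.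
- Weak points: ring A does not need the annulation, since its pattern comes from 1 in one step. A7 is an α-alkyl diazo ketone with an allylic CH2, so 1,2-hydrogen shift and carbene addition to its own prenyl alkene compete with the Wolff shift. A8 still requires the ring B pattern to be solved elsewhere, and as an ortho-substituted boronic acid it is a poor partner for a 5-oxygenated chromone.
- Comparison: this road spends the key reaction on the easy ring and leaves the hard ring to classical chemistry. The chosen plan sets against its shorter end game that the annulation is used where nothing else gives the pattern.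

Key step: step 8

Remarks. Prenyl = 3-methylbut-2-enyl; MOM = methoxymethyl; Chr = the 5,7-bis(methoxymethoxy)-6,8-diprenyl-4-oxo-4H-chromen-2-yl group. Compounds 1, 2, 4, 9 and 14 are taken as purchased. Assumption: by analogy with the face selectivity of bisphosphine CuH on 3-substituted cyclohexenones, the (S) ligand is taken to give the 2S flavanone; if the sense is opposite, the (R) ligand is used and nothing else changes.

## Route

Step 1
Reactants: 1 2,4,6-trihydroxyacetophenone; 2 prenyl bromide (1-bromo-3-methylbut-2-ene)
Product: 3 1-[2,4,6-trihydroxy-3,5-bis(3-methylbut-2-enyl)phenyl]ethanone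
Conditions: 2 (2.2 equiv), 10% aq. KOH, 0 °C → rt, N2
Reagents that add atoms: none
Why: Twofold C-alkylation of the phloroglucinol polyanion in water, where solvation of the phenoxide oxygens steers the allylic bromide to the two equivalent free ring carbons; mono-prenyl and geminal diprenyl by-products are expected and are removed by chromatography.

Step 2
Reactants: 3 1-[2,4,6-trihydroxy-3,5-bis(3-methylbut-2-enyl)phenyl]ethanone; 4 diethyl oxalate
Product: 6 ethyl 5,7-dihydroxy-6,8-bis(3-methylbut-2-enyl)-4-oxo-4H-chromene-2-carboxylate, via diketo ester 5 (not isolated)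
Conditions: NaOEt (6 equiv), 4 (4 equiv), EtOH, reflux; then conc. HCl (cat.), EtOH, 50 °C, short
Reagents that add atoms: none
Why: Claisen condensation of the methyl ketone with the oxalate followed by cyclodehydration, the classical chromone-2-carboxylate synthesis; the two ortho hydroxyls are equivalent so only one chromone can form, and the acid stage is brief and mild to spare the prenyl groups.

Step 3
Reactants: 6 ethyl 5,7-dihydroxy-6,8-bis(3-methylbut-2-enyl)-4-oxo-4H-chromene-2-carboxylate
Product: 7 ethyl 5,7-bis(methoxymethoxy)-6,8-bis(3-methylbut-2-enyl)-4-oxo-4H-chromene-2-carboxylate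
Conditions: NaH (2.6 equiv), MOMCl (3 equiv), DMF, 0 °C → rt
Reagents that add atoms: chloromethyl methyl ether (MOMCl), COCCl
Why: Williamson etherification of both phenols; NaH is used because the C5 hydroxyl is hydrogen-bonded to the C4 carbonyl and the C7 hydroxyl is flanked by two prenyl groups, and the small, hard chloride alkylates the phenoxides at oxygen.

Step 4
Reactants: 7 ethyl 5,7-bis(methoxymethoxy)-6,8-bis(3-methylbut-2-enyl)-4-oxo-4H-chromene-2-carboxylate
Product: 8 2-(hydroxymethyl)-5,7-bis(methoxymethoxy)-6,8-bis(3-methylbut-2-enyl)chromen-4-one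
Conditions: NaBH4 (1.5 equiv), EtOH–THF, 0 °C
Reagents that add atoms: none
Why: Chemoselective borohydride reduction: the ester on C2 is activated by the electron-poor pyranone ring, whereas the C4 carbonyl is a vinylogous ester and stays untouched, as is usual for chromone-2-carboxylates.

Step 5
Reactants: 8 2-(hydroxymethyl)-5,7-bis(methoxymethoxy)-6,8-bis(3-methylbut-2-enyl)chromen-4-one; 9 1-(triphenylphosphoranylidene)propan-2-one
Product: 11 (3E)-4-Chr-but-3-en-2-one, via chromone-2-carbaldehyde 10 (not isolated)
Conditions: activated MnO2 (15 equiv), 9 (1.3 equiv), CH2Cl2, rt → 40 °C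
Reagents that add atoms: none
Why: Tandem oxidation–Wittig olefination: MnO2 oxidises the allylic-type carbinol to aldehyde 10, which is trapped at once by the stabilised ylide, so the hydrate-prone aldehyde is never handled; the stabilised ylide gives the E enone.

Step 6
Reactants: 11 (3E)-4-Chr-but-3-en-2-one
Product: 13 (3E)-1-diazo-4-Chr-but-3-en-2-one, via trifluoroacetyl diketone 12 (not isolated)
Conditions: LiN(SiMe3)2 (1.1 equiv), THF, −78 °C; CF3CO2CH2CF3 (1.2 equiv); dil. HCl work-up; then MsN3 (1.5 equiv), Et3N (1.5 equiv), H2O (1 equiv), MeCN, rt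
Reagents that add atoms: methanesulfonyl azide, CS(=O)(=O)N=[N+]=[N-]
Why: Detrifluoroacetylative diazo transfer: the kinetic lithium enolate of the methyl ketone is C-acylated by the trifluoroacetate, and the activated diketone 12 takes the diazo group from the sulfonyl azide with loss of the trifluoroacetyl group; this is the established entry to α'-diazo enones, for which acylation of a diazoalkane fails.

Step 7
Reactants: 14 ethyl 4-methylpent-3-enoate
Product: 17 triisopropyl[(5-methylhex-4-en-1-yn-1-yl)oxy]silane, via dibromo enolate 15 (not isolated), via lithium ynolate 16 (not isolated)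
Conditions: CH2Br2 (1.1 equiv), lithium 2,2,6,6-tetramethylpiperidide, THF, −78 °C; LiN(SiMe3)2; n-BuLi, −78 → 20 °C; then i-Pr3SiCl, −78 → 20 °C
Reagents that add atoms: dibromomethane, BrCBr; chlorotriisopropylsilane, CC(C)[Si](Cl)(C(C)C)C(C)C
Why: Kowalski ester homologation stopped at the ynolate: LiCHBr2 adds to the ester, the dibromo enolate 15 undergoes Br/Li exchange and 1,2-shift of the prenylmethyl group to ynolate 16, and the bulky silyl chloride silylates 16 at oxygen.

Step 8
Reactants: 13 (3E)-1-diazo-4-Chr-but-3-en-2-one; 17 triisopropyl[(5-methylhex-4-en-1-yn-1-yl)oxy]silane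
Product: 22 2-[2-hydroxy-3-(3-methylbut-2-enyl)-4-(triisopropylsilyloxy)phenyl]-5,7-bis(methoxymethoxy)-6,8-bis(3-methylbut-2-enyl)chromen-4-one, via vinylketene 18 (not isolated), via vinylcyclobutenone 19 (not isolated), via dienylketene 20 (not isolated), via cyclohexadienone 21 (not isolated)
Conditions: 17 (1.5 equiv), hν (365 nm), ClCH2CH2Cl, 20 °C; then 80 °C
Reagents that add atoms: none
Why: This is the photochemical (second-generation) Danheiser benzannulation of an α'-diazo enone with a siloxyalkyne. Light expels N2 from 13 and the alkenyl group shifts to the carbene carbon (Wolff rearrangement, forming C5'–C6') to give vinylketene 18. The ketene C=C adds the alkyne in a [2+2] cycloaddition, the nucleophilic prenyl-bearing alkyne carbon bonding to the ketene carbonyl carbon (C2'–C3') and the silyloxy carbon to the former diazo carbon (C4'–C5'), which gives cyclobutenone 19. At 80 °C 19 opens by 4π-electrocyclic reversion to dienylketene 20, and ring B closes by thermal 6π-electrocyclisation (C1'–C2'), after which dienone 21 tautomerises to the phenol. No stereocentre persists, since the sp3 centres of 19 and 21 are erased by ring opening and enolisation. The step needs regiocontrol in the [2+2] event, which the polarisation of the ynol ether supplies, so that the ketene oxygen becomes O2', the silyloxy carbon C4' and the prenyl group lies between them at C3'. It also needs the ketene to prefer the alkyne over the prenyl double bonds, which the far higher nucleophilicity of the ynol ether secures, and a geometry fit for ring closure, which the E alkene provides by keeping the chromonyl group on the outside of the triene. Irradiation at 365 nm addresses the long-wavelength diazo band and limits direct excitation of the chromone.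

Step 9
Reactants: 22 2-[2-hydroxy-3-(3-methylbut-2-enyl)-4-(triisopropylsilyloxy)phenyl]-5,7-bis(methoxymethoxy)-6,8-bis(3-methylbut-2-enyl)chromen-4-one
Product: 23 2-[2-(methoxymethoxy)-3-(3-methylbut-2-enyl)-4-(triisopropylsilyloxy)phenyl]-5,7-bis(methoxymethoxy)-6,8-bis(3-methylbut-2-enyl)chromen-4-one
Conditions: NaH (1.3 equiv), MOMCl (1.5 equiv), THF–DMF, 0 °C → rt
Reagents that add atoms: chloromethyl methyl ether (MOMCl), COCCl
Why: Williamson etherification of the only free phenol; protection is required because a phenol would destroy the copper hydride of step 10, and an acetal is chosen so that it leaves together with the ring A acetals.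

Step 10
Reactants: 23 2-[2-(methoxymethoxy)-3-(3-methylbut-2-enyl)-4-(triisopropylsilyloxy)phenyl]-5,7-bis(methoxymethoxy)-6,8-bis(3-methylbut-2-enyl)chromen-4-one
Product: 24 (2S)-2-[2-(methoxymethoxy)-3-(3-methylbut-2-enyl)-4-(triisopropylsilyloxy)phenyl]-5,7-bis(methoxymethoxy)-6,8-bis(3-methylbut-2-enyl)-2,3-dihydrochromen-4-one
Conditions: Cu(OAc)2 (5 mol %), (S)-DTBM-SEGPHOS (5.5 mol %), (EtO)2MeSiH (2 equiv), t-BuOH (1.5 equiv), toluene, 0 °C
Reagents that add atoms: none
Why: Asymmetric CuH-catalysed conjugate reduction, known for β,β-disubstituted enones and for 2-substituted chromones: the bisphosphine-bound hydride is delivered to one face of C2 of the flat flavone, so the ligand alone sets the 2S centre; t-BuOH protonates the copper enolate quickly, which limits ring opening, and isolated trisubstituted alkenes do not react with CuH.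

Step 11
Reactants: 24 (2S)-2-[2-(methoxymethoxy)-3-(3-methylbut-2-enyl)-4-(triisopropylsilyloxy)phenyl]-5,7-bis(methoxymethoxy)-6,8-bis(3-methylbut-2-enyl)-2,3-dihydrochromen-4-one
Product: 26 (2S)-2-[2,4-dihydroxy-3-(3-methylbut-2-enyl)phenyl]-5,7-dihydroxy-6,8-bis(3-methylbut-2-enyl)-2,3-dihydrochromen-4-one, via 4'-phenol 25 (not isolated)
Conditions: Bu4NF, AcOH (1:1), THF, 0 °C; then 3 M HCl, MeOH, 25–40 °C
Reagents that add atoms: none
Why: Fluoride buffered with acetic acid cleaves the aryl silyl ether without leaving a free phenoxide that could open ring C through a quinone methide, and dilute methanolic HCl then exchanges the three acetals to volatile dimethoxymethane, the usual deprotection of prenylated flavanones; no stereocentre is made, and time and temperature are kept low to protect C2 and the prenyl groups.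

## Compound list

1 | 2,4,6-trihydroxyacetophenone | CC(=O)c1c(O)cc(O)cc1O | starting material
2 | prenyl bromide (1-bromo-3-methylbut-2-ene) | CC(C)=CCBr | starting material
3 | 1-[2,4,6-trihydroxy-3,5-bis(3-methylbut-2-enyl)phenyl]ethanone | CC(=O)c1c(O)c(CC=C(C)C)c(O)c(CC=C(C)C)c1O | intermediate
4 | diethyl oxalate | CCOC(=O)C(=O)OCC | starting material
5 | ethyl 2,4-dioxo-4-[2,4,6-trihydroxy-3,5-bis(3-methylbut-2-enyl)phenyl]butanoate | CCOC(=O)C(=O)CC(=O)c1c(O)c(CC=C(C)C)c(O)c(CC=C(C)C)c1O | intermediate
6 | ethyl 5,7-dihydroxy-6,8-bis(3-methylbut-2-enyl)-4-oxo-4H-chromene-2-carboxylate | CCOC(=O)c1cc(=O)c2c(O)c(CC=C(C)C)c(O)c(CC=C(C)C)c2o1 | intermediate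
7 | ethyl 5,7-bis(methoxymethoxy)-6,8-bis(3-methylbut-2-enyl)-4-oxo-4H-chromene-2-carboxylate | CCOC(=O)c1cc(=O)c2c(OCOC)c(CC=C(C)C)c(OCOC)c(CC=C(C)C)c2o1 | intermediate
8 | 2-(hydroxymethyl)-5,7-bis(methoxymethoxy)-6,8-bis(3-methylbut-2-enyl)chromen-4-one | OCc1cc(=O)c2c(OCOC)c(CC=C(C)C)c(OCOC)c(CC=C(C)C)c2o1 | intermediate
9 | 1-(triphenylphosphoranylidene)propan-2-one | CC(=O)C=P(c1ccccc1)(c1ccccc1)c1ccccc1 | starting material
10 | 5,7-bis(methoxymethoxy)-6,8-bis(3-methylbut-2-enyl)-4-oxo-4H-chromene-2-carbaldehyde | O=Cc1cc(=O)c2c(OCOC)c(CC=C(C)C)c(OCOC)c(CC=C(C)C)c2o1 | intermediate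
11 | (3E)-4-[5,7-bis(methoxymethoxy)-6,8-bis(3-methylbut-2-enyl)-4-oxo-4H-chromen-2-yl]but-3-en-2-one | CC(=O)/C=C/c1cc(=O)c2c(OCOC)c(CC=C(C)C)c(OCOC)c(CC=C(C)C)c2o1 | intermediate
12 | (5E)-6-[5,7-bis(methoxymethoxy)-6,8-bis(3-methylbut-2-enyl)-4-oxo-4H-chromen-2-yl]-1,1,1-trifluorohex-5-ene-2,4-dione | O=C(CC(=O)/C=C/c1cc(=O)c2c(OCOC)c(CC=C(C)C)c(OCOC)c(CC=C(C)C)c2o1)C(F)(F)F | intermediate
13 | (3E)-1-diazo-4-[5,7-bis(methoxymethoxy)-6,8-bis(3-methylbut-2-enyl)-4-oxo-4H-chromen-2-yl]but-3-en-2-one | [N-]=[N+]=CC(=O)/C=C/c1cc(=O)c2c(OCOC)c(CC=C(C)C)c(OCOC)c(CC=C(C)C)c2o1 | intermediate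
14 | ethyl 4-methylpent-3-enoate | CCOC(=O)CC=C(C)C | starting material
15 | lithium 1,1-dibromo-5-methylhexa-1,4-dien-2-olate | [Li+].[O-]C(CC=C(C)C)=C(Br)Br | intermediate
16 | lithium 5-methylhex-4-en-1-yn-1-olate | [Li+].[O-]C#CCC=C(C)C | intermediate
17 | triisopropyl[(5-methylhex-4-en-1-yn-1-yl)oxy]silane | CC(C)=CCC#CO[Si](C(C)C)(C(C)C)C(C)C | intermediate
18 | (3E)-4-[5,7-bis(methoxymethoxy)-6,8-bis(3-methylbut-2-enyl)-4-oxo-4H-chromen-2-yl]buta-1,3-dien-1-one | O=C=C/C=C/c1cc(=O)c2c(OCOC)c(CC=C(C)C)c(OCOC)c(CC=C(C)C)c2o1 | intermediate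
19 | 4-[(E)-2-Chr-ethenyl]-2-(3-methylbut-2-enyl)-3-(triisopropylsilyloxy)cyclobut-2-en-1-one (racemic at C4) | O=C1C(CC=C(C)C)=C(O[Si](C(C)C)(C(C)C)C(C)C)C1/C=C/c1cc(=O)c2c(OCOC)c(CC=C(C)C)c(OCOC)c(CC=C(C)C)c2o1 | intermediate
20 | (3E,5E)-6-Chr-2-(3-methylbut-2-enyl)-3-(triisopropylsilyloxy)hexa-1,3,5-trien-1-one | O=C=C(CC=C(C)C)\C(O[Si](C(C)C)(C(C)C)C(C)C)=C/C=C/c1cc(=O)c2c(OCOC)c(CC=C(C)C)c(OCOC)c(CC=C(C)C)c2o1 | intermediate
21 | 6-Chr-2-(3-methylbut-2-enyl)-3-(triisopropylsilyloxy)cyclohexa-2,4-dien-1-one (racemic at C6) | O=C1C(CC=C(C)C)=C(O[Si](C(C)C)(C(C)C)C(C)C)C=CC1c1cc(=O)c2c(OCOC)c(CC=C(C)C)c(OCOC)c(CC=C(C)C)c2o1 | intermediate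
22 | 2-[2-hydroxy-3-(3-methylbut-2-enyl)-4-(triisopropylsilyloxy)phenyl]-5,7-bis(methoxymethoxy)-6,8-bis(3-methylbut-2-enyl)chromen-4-one | CC(C)=CCc1c(O[Si](C(C)C)(C(C)C)C(C)C)ccc(-c2cc(=O)c3c(OCOC)c(CC=C(C)C)c(OCOC)c(CC=C(C)C)c3o2)c1O | intermediate
23 | 2-[2-(methoxymethoxy)-3-(3-methylbut-2-enyl)-4-(triisopropylsilyloxy)phenyl]-5,7-bis(methoxymethoxy)-6,8-bis(3-methylbut-2-enyl)chromen-4-one | CC(C)=CCc1c(O[Si](C(C)C)(C(C)C)C(C)C)ccc(-c2cc(=O)c3c(OCOC)c(CC=C(C)C)c(OCOC)c(CC=C(C)C)c3o2)c1OCOC | intermediate
24 | (2S)-2-[2-(methoxymethoxy)-3-(3-methylbut-2-enyl)-4-(triisopropylsilyloxy)phenyl]-5,7-bis(methoxymethoxy)-6,8-bis(3-methylbut-2-enyl)-2,3-dihydrochromen-4-one | CC(C)=CCc1c(O[Si](C(C)C)(C(C)C)C(C)C)ccc([C@@H]2CC(=O)c3c(OCOC)c(CC=C(C)C)c(OCOC)c(CC=C(C)C)c3O2)c1OCOC | intermediate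
25 | (2S)-2-[4-hydroxy-2-(methoxymethoxy)-3-(3-methylbut-2-enyl)phenyl]-5,7-bis(methoxymethoxy)-6,8-bis(3-methylbut-2-enyl)-2,3-dihydrochromen-4-one | CC(C)=CCc1c(O)ccc([C@@H]2CC(=O)c3c(OCOC)c(CC=C(C)C)c(OCOC)c(CC=C(C)C)c3O2)c1OCOC | intermediate
26 | (2S)-2-[2,4-dihydroxy-3-(3-methylbut-2-enyl)phenyl]-5,7-dihydroxy-6,8-bis(3-methylbut-2-enyl)-2,3-dihydrochromen-4-one | CC(C)=CCc1c(O)ccc([C@@H]2CC(=O)c3c(O)c(CC=C(C)C)c(O)c(CC=C(C)C)c3O2)c1O | target

## Step count and risks

Total: 11 steps. Longest linear sequence: 10 steps (steps 1–6 and 8–11); step 7 is a one-step branch that joins at step 8.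

**Step 8 (key step).** The chromone and the extended dienone of 13 absorb in the same region as the diazo band, and the product flavone filters light as it forms. The likely failures are therefore E/Z isomerisation of the alkene, photoaddition of the excited chromone to a prenyl double bond, and incomplete Wolff rearrangement.
- Fallback: the same annulation is run on a carrier without a chromone, and ring C is closed afterwards. It sets out from 17 and 3 and comes back at 23.
- Ethyl (2E)-4-oxopent-2-enoate F1 would be taken through the diazo transfer of step 6 to ethyl (2E)-5-diazo-4-oxopent-2-enoate F2.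
- Irradiation of F2 with 17 and heating would give ethyl 2-hydroxy-3-(3-methylbut-2-enyl)-4-(triisopropylsilyloxy)benzoate F3, in which the ester marks C1'.
- MOMCl and NaH would give ethyl 2-(methoxymethoxy)-3-(3-methylbut-2-enyl)-4-(triisopropylsilyloxy)benzoate F4.
- In parallel, 3 would be converted with MOMCl and i-Pr2NEt into 1-[2-hydroxy-4,6-bis(methoxymethoxy)-3,5-bis(3-methylbut-2-enyl)phenyl]ethanone F5, the chelated hydroxyl staying free.
- The dianion of F5 (LiN(SiMe3)2, 3 equiv) would be acylated at carbon by F4 to give 1-[2-hydroxy-4,6-bis(methoxymethoxy)-3,5-bis(3-methylbut-2-enyl)phenyl]-3-[2-(methoxymethoxy)-3-(3-methylbut-2-enyl)-4-(triisopropylsilyloxy)phenyl]propane-1,3-dione F6.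
- Buffered cyclodehydration of F6 (NaOAc, AcOH, warm) would close the pyranone to 23; any acetal lost at this point would be restored by repeating the MOMCl treatment before step 10.

**Step 10.** The 2-aryl group is twisted and flanked by a 2'-acetal and a 3'-prenyl group, so hydride transfer to C2 may be slow or poorly face-selective. Competing 1,2-reduction of C4 and ring opening of the copper enolate would also erode the result, and the sense of induction is an assumption.
- Fallback: reduction without stereocontrol followed by kinetic resolution, from 23 back to 24.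
- Conjugate reduction of 23 with LiBH(s-Bu)3 (THF, −78 °C) would give the racemic flavanone F7 (racemic form of 24).
- Transfer hydrogenation with Cp*RhCl[(R,R)-TsDPEN] and HCO2H/Et3N is expected, by the usual sense for aryl ketones, to reduce the 2R ketone faster to the cis alcohol (2R,4R)-2-[2-(methoxymethoxy)-3-(3-methylbut-2-enyl)-4-(triisopropylsilyloxy)phenyl]-5,7-bis(methoxymethoxy)-6,8-bis(3-methylbut-2-enyl)chroman-4-ol F8 and to leave 24, which is separated by chromatography.

**Step 11.** Acid may ionise the C2–O1 bond of the electron-rich flavanone, with loss of configurational purity, or may add a phenol across a neighbouring prenyl double bond.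
- Fallback: the protecting groups are changed while the molecule is still an achiral flavone, so that the flavanone never meets acid. It sets out from 23 and comes back at 26.
- 23 would be stripped with Bu4NF and then methanolic HCl to 2-[2,4-dihydroxy-3-(3-methylbut-2-enyl)phenyl]-5,7-dihydroxy-6,8-bis(3-methylbut-2-enyl)chromen-4-one F9.
- Silylation (t-BuMe2SiOTf, 2,6-lutidine) would give the tetrakis(tert-butyldimethylsilyl) ether of that flavone F10.
- Reduction under the conditions of step 10 would give the (2S)-tetrakis(tert-butyldimethylsilyloxy)flavanone F11.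
- Et3N·3HF in THF at 0 °C would then give 26.

**Step 6.** The enone of 11 is conjugated through to the chromone carbonyl and is a strong acceptor, so the amide base may add to it or the enolate may oligomerise before it is acylated.
- Fallback: the diazo ketone is brought in as an olefination reagent, from 8 back to 13.
- 8 would be oxidised with MnO2 alone and aldehyde 10 isolated.
- Horner–Wadsworth–Emmons reaction of 10 with diethyl (3-diazo-2-oxopropyl)phosphonate F12 (LiCl, i-Pr2NEt, MeCN) would give 13 directly as the E isomer.

**Step 7.** The lithium amide may enolise the β,γ-unsaturated ester before the carbenoid adds, and the excess base may shift the skipped double bond or isomerise the propargylic position.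
- Fallback: the ynolate is made by oxidation of an acetylide, from 2 back to 17.
- 2 would be coupled with ethynylmagnesium bromide (CuCl cat., THF) to give 5-methylhex-4-en-1-yne F13.
- Lithiation (n-BuLi), oxidation of the acetylide with LiOOt-Bu to ynolate 16 and silylation with i-Pr3SiOTf would give 17.

## Further compounds

F1 | step 8 | ethyl (2E)-4-oxopent-2-enoate | CCOC(=O)/C=C/C(C)=O
F2 | step 8 | ethyl (2E)-5-diazo-4-oxopent-2-enoate | CCOC(=O)/C=C/C(=O)C=[N+]=[N-]
F3 | step 8 | ethyl 2-hydroxy-3-(3-methylbut-2-enyl)-4-(triisopropylsilyloxy)benzoate | CCOC(=O)c1ccc(O[Si](C(C)C)(C(C)C)C(C)C)c(CC=C(C)C)c1O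
F4 | step 8 | ethyl 2-(methoxymethoxy)-3-(3-methylbut-2-enyl)-4-(triisopropylsilyloxy)benzoate | CCOC(=O)c1ccc(O[Si](C(C)C)(C(C)C)C(C)C)c(CC=C(C)C)c1OCOC
F5 | step 8 | 1-[2-hydroxy-4,6-bis(methoxymethoxy)-3,5-bis(3-methylbut-2-enyl)phenyl]ethanone | CC(=O)c1c(O)c(CC=C(C)C)c(OCOC)c(CC=C(C)C)c1OCOC
F6 | step 8 | 1-[2-hydroxy-4,6-bis(methoxymethoxy)-3,5-bis(3-methylbut-2-enyl)phenyl]-3-[2-(methoxymethoxy)-3-(3-methylbut-2-enyl)-4-(triisopropylsilyloxy)phenyl]propane-1,3-dione | CC(C)=CCc1c(O[Si](C(C)C)(C(C)C)C(C)C)ccc(C(=O)CC(=O)c2c(O)c(CC=C(C)C)c(OCOC)c(CC=C(C)C)c2OCOC)c1OCOC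
F7 | step 10 | racemic 2-[2-(methoxymethoxy)-3-(3-methylbut-2-enyl)-4-(triisopropylsilyloxy)phenyl]-5,7-bis(methoxymethoxy)-6,8-bis(3-methylbut-2-enyl)-2,3-dihydrochromen-4-one | CC(C)=CCc1c(O[Si](C(C)C)(C(C)C)C(C)C)ccc(C2CC(=O)c3c(OCOC)c(CC=C(C)C)c(OCOC)c(CC=C(C)C)c3O2)c1OCOC
F8 | step 10 | (2R,4R)-2-[2-(methoxymethoxy)-3-(3-methylbut-2-enyl)-4-(triisopropylsilyloxy)phenyl]-5,7-bis(methoxymethoxy)-6,8-bis(3-methylbut-2-enyl)chroman-4-ol | CC(C)=CCc1c(O[Si](C(C)C)(C(C)C)C(C)C)ccc([C@H]2C[C@@H](O)c3c(OCOC)c(CC=C(C)C)c(OCOC)c(CC=C(C)C)c3O2)c1OCOC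
F9 | step 11 | 2-[2,4-dihydroxy-3-(3-methylbut-2-enyl)phenyl]-5,7-dihydroxy-6,8-bis(3-methylbut-2-enyl)chromen-4-one | CC(C)=CCc1c(O)ccc(-c2cc(=O)c3c(O)c(CC=C(C)C)c(O)c(CC=C(C)C)c3o2)c1O
F10 | step 11 | 2-[2,4-bis(tert-butyldimethylsilyloxy)-3-(3-methylbut-2-enyl)phenyl]-5,7-bis(tert-butyldimethylsilyloxy)-6,8-bis(3-methylbut-2-enyl)chromen-4-one | CC(C)=CCc1c(O[Si](C)(C)C(C)(C)C)ccc(-c2cc(=O)c3c(O[Si](C)(C)C(C)(C)C)c(CC=C(C)C)c(O[Si](C)(C)C(C)(C)C)c(CC=C(C)C)c3o2)c1O[Si](C)(C)C(C)(C)C
F11 | step 11 | (2S)-2-[2,4-bis(tert-butyldimethylsilyloxy)-3-(3-methylbut-2-enyl)phenyl]-5,7-bis(tert-butyldimethylsilyloxy)-6,8-bis(3-methylbut-2-enyl)-2,3-dihydrochromen-4-one | CC(C)=CCc1c(O[Si](C)(C)C(C)(C)C)ccc([C@@H]2CC(=O)c3c(O[Si](C)(C)C(C)(C)C)c(CC=C(C)C)c(O[Si](C)(C)C(C)(C)C)c(CC=C(C)C)c3O2)c1O[Si](C)(C)C(C)(C)C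
F12 | step 6 | diethyl (3-diazo-2-oxopropyl)phosphonate | CCOP(=O)(CC(=O)C=[N+]=[N-])OCC
F13 | step 7 | 5-methylhex-4-en-1-yne | C#CCC=C(C)C
A1 | alternative 1 | 6,8,3'-triallyl-5,7,2'-trihydroxy-4'-(methoxymethoxy)flavone | C=CCc1c(O)c(CC=C)c2oc(-c3ccc(OCOC)c(CC=C)c3O)cc(=O)c2c1O
A2 | alternative 1 | 5,7,2'-tris(allyloxy)-4'-(methoxymethoxy)flavone | C=CCOc1cc(OCC=C)c2c(=O)cc(-c3ccc(OCOC)cc3OCC=C)oc2c1
A3 | alternative 2 | (2S)-cis-5,2'-dihydroxy-4-methoxy-7,4'-bis(tert-butyldimethylsilyloxy)-6,8,3'-triprenylflavan | CC(C)=CCc1c(O[Si](C)(C)C(C)(C)C)ccc([C@@H]2C[C@H](OC)c3c(O)c(CC=C(C)C)c(O[Si](C)(C)C(C)(C)C)c(CC=C(C)C)c3O2)c1O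
A4 | alternative 2 | 3-(tert-butyldimethylsilyloxy)-6-ethenyl-2-(3-methylbut-2-enyl)phenol | C=Cc1ccc(O[Si](C)(C)C(C)(C)C)c(CC=C(C)C)c1O
A5 | alternative 2 | 4-(tert-butyldimethylsilyloxy)-2,6-dihydroxy-3,5-bis(3-methylbut-2-enyl)benzaldehyde | O=Cc1c(O)c(CC=C(C)C)c(O[Si](C)(C)C(C)(C)C)c(CC=C(C)C)c1O
A6 | alternative 3 | 5-hydroxy-6,8-bis(3-methylbut-2-enyl)-7-(triisopropylsilyloxy)chromen-4-one | CC(C)=CCc1c(O)c2c(=O)ccoc2c(CC=C(C)C)c1O[Si](C(C)C)(C(C)C)C(C)C
A7 | alternative 3 | 2-diazo-5-methyl-1-(4-oxo-4H-pyran-2-yl)hex-4-en-1-one | CC(C)=CCC(=[N+]=[N-])C(=O)c1cc(=O)cco1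
A8 | alternative 3 | [2,4-bis(methoxymethoxy)-3-(3-methylbut-2-enyl)phenyl]boronic acid | COCOc1ccc(B(O)O)c(OCOC)c1CC=C(C)C
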